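**Retrosynthetic overview**

1. The strategy rests on ring A: a methylenecyclohexane whose exocyclic C4=C15 bond lies next to the ring-fusion bond C5–C10, with C10 quaternary (CH3 and C9). This is the pattern left when the γ-carbon (C5) of an allylsilane attacks an electrophilic C10 and silicon leaves from C15.
2. Endgame: hydroxyquinone ⇐ 2,5-dimethoxyquinone ⇐ tetramethoxyarene; the C11–aryl bond comes from aryllithium addition to the C11 aldehyde followed by radical deoxygenation.
3. C8/C9: CH3-8 by hydroxyl-directed hydrogenation of the 8(12)-alkene from the α face. At C9 one malonate ester becomes the β-CH3; the other is removed (Krapcho) and replaced by an α-CH2OH (C11) through face-selective enolate hydroxymethylation.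
4. Ring B (formed second): Conia-ene closure C8–C9 of the malonate onto the terminal alkyne. Ring A (formed first): copper–bis(oxazoline)-catalysed intramolecular Hosomi–Sakurai conjugate addition forming C5–C10.
5. Precursor: anti-carbomagnesiation of hepta-2,6-diyn-1-ol with Me3SiCH2MgCl fixes the allylsilane geometry; allylic chloride/Grignard coupling and Knoevenagel condensation complete it.

Key step: step 7

Remark (locants): C1–C5 and C10 are ring A, C5–C10 ring B, C15 the methylidene carbon on C4, C12 the carbon on C8, C11 the carbon on C9 that ends as ArCH2; α is the face of H-5, β the face of CH3-10.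
Remark (ligand): the enantiomer is chosen to give the (1S,2S) product in step 7; one calibration run settles the sense of induction.
Remark (geometry): the allylsilane in 9, 10 and 12 is (Z) by the sequence rule, i.e. CH2SiMe3 is cis to the butynyl chain.

**Step 1**
Reactants: 1 hexa-1,5-diyne (3 equiv, commercial solution)
Product: 3 hepta-2,6-diyn-1-ol, via lithium hexadiynide 2 (not isolated)
Conditions: n-BuLi (1.0 equiv), THF, −78 °C; (CH2O)n, −78 °C → rt; H2O
Reagents that add atoms: formaldehyde (from paraformaldehyde), C=O
Why: Monolithiation of the diyne, used in excess to suppress double reaction, and addition of the acetylide to formaldehyde is a standard alkynylation that gives the propargylic alcohol without forming a stereocentre.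

**Step 2**
Reactants: 3 hepta-2,6-diyn-1-ol
Product: 4 (2Z)-2-[(trimethylsilyl)methyl]hept-2-en-6-yn-1-ol
Conditions: Me3SiCH2MgCl (4 equiv), CuI (15 mol %), THF/Et2O, reflux; H2O
Reagents that add atoms: (trimethylsilyl)methylmagnesium chloride, C[Si](C)(C)C[Mg]Cl
Why: Copper-catalysed anti-carbomagnesiation of a propargylic alkoxide puts CH2SiMe3 on the carbon next to the carbinol and magnesium on the distal carbon inside a five-membered alkoxide chelate, so that after protonation CH2SiMe3 is cis to the butynyl chain, while the remote alkyne is only held as its magnesium acetylide.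

**Step 3**
Reactants: 4 (2Z)-2-[(trimethylsilyl)methyl]hept-2-en-6-yn-1-ol
Product: 6 [(2E)-2-(chloromethyl)hept-2-en-6-yn-1-yl]trimethylsilane, via allylic mesylate 5 (not isolated)
Conditions: MsCl (1.2 equiv), LiCl (3 equiv), 2,4,6-collidine (1.5 equiv), DMF, 0 °C
Reagents that add atoms: lithium chloride, [Li+].[Cl-]
Why: Mesylation with in situ chloride displacement under buffered conditions is an SN2 allylic chlorination at the primary carbon that leaves the acid-sensitive allylsilane and the alkene geometry untouched (the descriptor changes to E only because CH2Cl outranks CH2Si).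

**Step 4**
Reactants: 6 [(2E)-2-(chloromethyl)hept-2-en-6-yn-1-yl]trimethylsilane; 7 2-(2-bromoethyl)-2-methyl-1,3-dioxolane
Product: 9 2-methyl-2-[(4Z)-4-[(trimethylsilyl)methyl]non-4-en-8-yn-1-yl]-1,3-dioxolane, via ketal Grignard reagent 8 (not isolated)
Conditions: 7, Mg, THF, 25 °C; then 6 (8 used at 2.3 equiv), Li2CuCl4 (5 mol %), THF, −40 → 0 °C; H2O
Reagents that add atoms: none
Why: Copper-catalysed cross-coupling of a Grignard reagent with a primary allylic chloride proceeds at the unsubstituted α-carbon with retention of alkene geometry, the extra equivalent of Grignard only parking the terminal alkyne as an acetylide, which is a non-transferable ligand on copper.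

**Step 5**
Reactants: 9 2-methyl-2-[(4Z)-4-[(trimethylsilyl)methyl]non-4-en-8-yn-1-yl]-1,3-dioxolane
Product: 10 (6Z)-6-[(trimethylsilyl)methyl]undec-6-en-10-yn-2-one
Conditions: PPTS (0.2 equiv), acetone/H2O, 50 °C
Reagents that add atoms: water, O
Why: Acid-catalysed ketal hydrolysis with a weak pyridinium acid unmasks the methyl ketone without protodesilylating the allylsilane.

**Step 6**
Reactants: 10 (6Z)-6-[(trimethylsilyl)methyl]undec-6-en-10-yn-2-one; 11 dimethyl malonate
Product: 12 dimethyl 2-[(6Z)-6-[(trimethylsilyl)methyl]undec-6-en-10-yn-2-ylidene]propanedioate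
Conditions: TiCl4 (2 equiv), pyridine (4 equiv), THF, 0 °C → rt
Reagents that add atoms: none
Why: The titanium tetrachloride/pyridine variant of the Knoevenagel condensation is the standard way to condense a malonate ester with a ketone, and titanium complexed by THF and pyridine is too weak a Lewis acid to trigger the allylsilane.

**Step 7**
Reactants: 12 dimethyl 2-[(6Z)-6-[(trimethylsilyl)methyl]undec-6-en-10-yn-2-ylidene]propanedioate
Product: 13 dimethyl 2-[(1S,2S)-2-(but-3-yn-1-yl)-1-methyl-3-methylidenecyclohexyl]propanedioate
Conditions: the appropriate enantiomer of [Cu(t-Bu-box)](SbF6)2 (10 mol %), (CF3)2CHOH (1.5 equiv), CH2Cl2, −20 °C → rt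
Reagents that add atoms: none
Why: Proposed new method: the bis(oxazoline)copper(II) dication chelates both ester carbonyls of 12 and so activates C10; the allylsilane γ-carbon C5 adds to C10 to give a tertiary β-silyl cation at C4, which loses Me3Si+ to leave the C4=C15 methylidene, while hexafluoroisopropanol takes up the silyl group, protonates C9 and frees the catalyst. The closest known reactions are the Lewis-acid-promoted intramolecular Hosomi–Sakurai conjugate allylation of alkylidene 1,3-dicarbonyl compounds and the copper–bis(oxazoline)-catalysed Mukaiyama–Michael addition of silyl nucleophiles to alkylidene malonates; new here are an allylsilane as the nucleophile, a β,β-disubstituted acceptor and enantiofacial control at a quaternary carbon. Ring A closes through C5–C10 in a 6-exo-trig mode at the acceptor (C9 stays outside the ring), which is 6-endo with respect to the allylsilane C4=C5 bond. C10 is set by the ligand, whose tert-butyl groups should leave only one face of the bound C10=C9 bond open to the folded tether. C5 is set relative to C10 by a chair-like transition state: allylic strain places the chelated malonyl unit equatorial, and the butynyl chain is equatorial because CH2SiMe3 is cis to it, so CH3-10 and H-5 end trans-diaxial. The step needs C-allylation through C5 to outrun protodesilylation and any uncatalysed racemic pathway; the absence of a Brønsted acid stronger than the fluoro alcohol and the inertness of 12 without Lewis acid should secure this, with the terminal alkyne a spectator.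

**Step 8**
Reactants: 13 dimethyl 2-[(1S,2S)-2-(but-3-yn-1-yl)-1-methyl-3-methylidenecyclohexyl]propanedioate
Product: 14 dimethyl (4aS,8aS)-8a-methyl-2,5-dimethylideneoctahydronaphthalene-1,1(2H)-dicarboxylate (trans-decalin; 9,9-diester, 4(15)- and 8(12)-methylidene)
Conditions: In(OTf)3 (10 mol %), DBU (10 mol %), toluene, 110 °C
Reagents that add atoms: none
Why: Indium(III)-catalysed Conia-ene cycloisomerisation adds the malonate enolate across the unactivated terminal alkyne in a 6-exo-dig mode, forming C8–C9 and the 8(12)-methylidene; the ring fusion is already fixed by C5 and C10, and C9 is not stereogenic.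

**Step 9**
Reactants: 14 dimethyl (4aS,8aS)-8a-methyl-2,5-dimethylideneoctahydronaphthalene-1,1(2H)-dicarboxylate
Product: 15 methyl (4aS,8aS)-8a-methyl-2,5-dimethylidenedecahydronaphthalene-1-carboxylate (mixture of C9 epimers)
Conditions: LiCl (3 equiv), H2O (2 equiv), DMSO, 160 °C
Reagents that add atoms: none
Why: Krapcho demethoxycarbonylation removes one of the geminal esters under neutral conditions that leave both exocyclic alkenes alone, and the C9 epimers converge because C9 is planarised in the next step.

**Step 10**
Reactants: 15 methyl (4aS,8aS)-8a-methyl-2,5-dimethylidenedecahydronaphthalene-1-carboxylate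
Product: 17 methyl (1S,4aS,8aS)-1-(hydroxymethyl)-8a-methyl-2,5-dimethylidenedecahydronaphthalene-1-carboxylate (9β-CO2Me and 9α-CH2OH), via lithium dienolate 16 (not isolated)
Conditions: LDA (1.3 equiv), THF/DMPU, −78 → −40 °C; CH2O (gas, from cracked paraformaldehyde), −78 °C; H2O
Reagents that add atoms: formaldehyde, C=O
Why: α-Alkylation of an ester dienolate with formaldehyde (aldol-type hydroxymethylation) should occur at C9 from the α face, anti to the axial C10 methyl that screens the β face, setting C9 with CH2OH α (axial) and CO2Me β (equatorial) and keeping the 8(12)-alkene exocyclic.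

**Step 11**
Reactants: 17 methyl (1S,4aS,8aS)-1-(hydroxymethyl)-8a-methyl-2,5-dimethylidenedecahydronaphthalene-1-carboxylate
Product: 18 methyl (1S,2S,4aS,8aS)-1-(hydroxymethyl)-2,8a-dimethyl-5-methylidenedecahydronaphthalene-1-carboxylate (8β-CH3)
Conditions: [Ir(cod)(PCy3)(py)]PF6 (2.5 mol %), H2 (1 atm, stopped after 1 equiv), CH2Cl2, 0 °C
Reagents that add atoms: none
Why: In this hydroxyl-directed homogeneous hydrogenation the axial 9α-CH2OH binds iridium and delivers hydrogen to the α face of the neighbouring 8(12)-alkene (the β face is also blocked by CH3-10), setting C8 with its methyl β, while the distant 4(15)-alkene cannot chelate and should be left behind.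

**Step 12**
Reactants: 18 methyl (1S,2S,4aS,8aS)-1-(hydroxymethyl)-2,8a-dimethyl-5-methylidenedecahydronaphthalene-1-carboxylate
Product: 19 (1S,2S,4aS,8aS)-1-(hydroxymethyl)-2,8a-dimethyl-5-methylidenedecahydronaphthalene-1-carbaldehyde
Conditions: DIBAL-H (3 equiv), CH2Cl2, −78 → −40 °C; aq. Rochelle salt
Reagents that add atoms: none
Why: Partial reduction of a hindered methyl ester with DIBAL-H at low temperature should stop at the aldehyde because the tetrahedral aluminium hemiacetal, chelated to the neighbouring aluminium alkoxide, survives until work-up.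

**Step 13**
Reactants: 19 (1S,2S,4aS,8aS)-1-(hydroxymethyl)-2,8a-dimethyl-5-methylidenedecahydronaphthalene-1-carbaldehyde
Product: 21 [(1R,2S,4aS,8aS)-1,2,8a-trimethyl-5-methylidenedecahydronaphthalen-1-yl]methanol (9β-CH3 and 9α-CH2OH), via hydrazone 20 (not isolated)
Conditions: N2H4·H2O (10 equiv), diethylene glycol, 130 °C; then KOH (5 equiv), 200 °C
Reagents that add atoms: none
Why: Wolff–Kishner reduction (Huang-Minlon procedure) converts the neopentyl aldehyde into the C9 methyl group, the hydrazone being formed before base is added so that the β-hydroxy aldehyde cannot undergo retro-aldol cleavage, and unconjugated exocyclic alkenes tolerate these conditions.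

**Step 14**
Reactants: 21 [(1R,2S,4aS,8aS)-1,2,8a-trimethyl-5-methylidenedecahydronaphthalen-1-yl]methanol
Product: 22 (1R,2S,4aS,8aS)-1,2,8a-trimethyl-5-methylidenedecahydronaphthalene-1-carbaldehyde
Conditions: Dess–Martin periodinane (1.5 equiv), CH2Cl2, rt
Reagents that add atoms: none
Why: Dess–Martin oxidation turns the neopentyl primary alcohol into the non-enolisable C11 aldehyde under near-neutral conditions.

**Step 15**
Reactants: 22 (1R,2S,4aS,8aS)-1,2,8a-trimethyl-5-methylidenedecahydronaphthalene-1-carbaldehyde; 23 1,2,4,5-tetramethoxybenzene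
Product: 26 O-{(2,3,5,6-tetramethoxyphenyl)[(1R,2S,4aS,8aS)-1,2,8a-trimethyl-5-methylidenedecahydronaphthalen-1-yl]methyl} S-methyl carbonodithioate (C11 epimers), via aryllithium 24 (not isolated), via lithium alkoxide 25 (not isolated)
Conditions: 23 (2.5 equiv), n-BuLi (2.4 equiv), THF, 0 °C; 22, −78 → 0 °C; CS2 (6 equiv), 0 °C → rt; MeI (6 equiv), rt
Reagents that add atoms: carbon disulfide, S=C=S; iodomethane, CI
Why: Directed ortho-lithiation of the arene between two methoxy groups, 1,2-addition of the aryllithium to the aldehyde and trapping of the alkoxide as its S-methyl xanthate are standard operations run in one flask, and the new C11 stereocentre is removed in the next step.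

**Step 16**
Reactants: 26 O-{(2,3,5,6-tetramethoxyphenyl)[(1R,2S,4aS,8aS)-1,2,8a-trimethyl-5-methylidenedecahydronaphthalen-1-yl]methyl} S-methyl carbonodithioate
Product: 27 1,2,4,5-tetramethoxy-3-{[(1R,2S,4aS,8aS)-1,2,8a-trimethyl-5-methylidenedecahydronaphthalen-1-yl]methyl}benzene
Conditions: n-Bu3SnH (3 equiv, 0.3 M), AIBN (0.2 equiv), toluene, 100 °C
Reagents that add atoms: none
Why: In this Barton–McCombie deoxygenation the benzylic C–O bond fragments readily and the benzylic radical is reduced by the stannane, kept concentrated so that hydrogen transfer beats addition to the 4(15)-alkene.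

**Step 17**
Reactants: 27 1,2,4,5-tetramethoxy-3-{[(1R,2S,4aS,8aS)-1,2,8a-trimethyl-5-methylidenedecahydronaphthalen-1-yl]methyl}benzene
Product: 28 2,5-dimethoxy-3-{[(1R,2S,4aS,8aS)-1,2,8a-trimethyl-5-methylidenedecahydronaphthalen-1-yl]methyl}cyclohexa-2,5-diene-1,4-dione
Conditions: (NH4)2Ce(NO3)6 (2.5 equiv), MeCN/H2O (2:1), 0 °C
Reagents that add atoms: water, O
Why: Oxidative demethylation of a para-dimethoxyarene by cerium(IV) gives the 2,5-dimethoxy-1,4-benzoquinone, the quinone oxygens coming from water, under conditions too cold and brief to attack the isolated alkene.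

**Step 18**
Reactants: 28 2,5-dimethoxy-3-{[(1R,2S,4aS,8aS)-1,2,8a-trimethyl-5-methylidenedecahydronaphthalen-1-yl]methyl}cyclohexa-2,5-diene-1,4-dione
Product: 29 2-hydroxy-5-methoxy-3-{[(1R,2S,4aS,8aS)-1,2,8a-trimethyl-5-methylidenedecahydronaphthalen-1-yl]methyl}cyclohexa-2,5-diene-1,4-dione (CNP0109104.1)
Conditions: 2 M aq. KOH, MeOH, rt; then 1 M HCl to pH 3, 0 °C
Reagents that add atoms: potassium hydroxide, [K+].[OH-]
Why: Hydroxide adds and methoxide leaves at a vinylogous ester carbon; the methoxy group flanked by the alkyl substituent is twisted out of conjugation and should be the one hydrolysed, and the resulting hydroxyquinone anion resists a second attack, giving the 2-hydroxy-5-methoxy pattern.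

**Compound list**

1 | hexa-1,5-diyne | C#CCCC#C | starting material
2 | lithium hexa-1,5-diyn-1-ide | [Li]C#CCCC#C | intermediate (not isolated)
3 | hepta-2,6-diyn-1-ol | OCC#CCCC#C | intermediate
4 | (2Z)-2-[(trimethylsilyl)methyl]hept-2-en-6-yn-1-ol | OC/C(C[Si](C)(C)C)=C/CCC#C | intermediate
5 | (2Z)-2-[(trimethylsilyl)methyl]hept-2-en-6-yn-1-yl methanesulfonate | CS(=O)(=O)OC/C(C[Si](C)(C)C)=C/CCC#C | intermediate (not isolated)
6 | [(2E)-2-(chloromethyl)hept-2-en-6-yn-1-yl]trimethylsilane | ClC/C(C[Si](C)(C)C)=C/CCC#C | intermediate
7 | 2-(2-bromoethyl)-2-methyl-1,3-dioxolane | CC1(CCBr)OCCO1 | starting material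
8 | [2-(2-methyl-1,3-dioxolan-2-yl)ethyl]magnesium bromide | CC1(CC[Mg]Br)OCCO1 | intermediate (not isolated)
9 | 2-methyl-2-[(4Z)-4-[(trimethylsilyl)methyl]non-4-en-8-yn-1-yl]-1,3-dioxolane | CC1(CCC/C(C[Si](C)(C)C)=C/CCC#C)OCCO1 | intermediate
10 | (6Z)-6-[(trimethylsilyl)methyl]undec-6-en-10-yn-2-one | CC(=O)CCC/C(C[Si](C)(C)C)=C/CCC#C | intermediate
11 | dimethyl malonate | COC(=O)CC(=O)OC | starting material
12 | dimethyl 2-[(6Z)-6-[(trimethylsilyl)methyl]undec-6-en-10-yn-2-ylidene]propanedioate | COC(=O)C(C(=O)OC)=C(C)CCC/C(C[Si](C)(C)C)=C/CCC#C | intermediate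
13 | dimethyl 2-[(1S,2S)-2-(but-3-yn-1-yl)-1-methyl-3-methylidenecyclohexyl]propanedioate | C=C1CCC[C@@](C(C(=O)OC)C(=O)OC)(C)[C@H]1CCC#C | intermediate
14 | dimethyl (4aS,8aS)-8a-methyl-2,5-dimethylideneoctahydronaphthalene-1,1(2H)-dicarboxylate | C=C1CCC[C@@]2(C)[C@H]1CCC(=C)C2(C(=O)OC)C(=O)OC | intermediate
15 | methyl (4aS,8aS)-8a-methyl-2,5-dimethylidenedecahydronaphthalene-1-carboxylate (C1 epimers) | C=C1CCC[C@@]2(C)[C@H]1CCC(=C)C2C(=O)OC | intermediate
16 | lithium dienolate of 15 | C=C1CCC[C@@]2(C)[C@H]1CCC(=C)C2=C(O[Li])OC | intermediate (not isolated)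
17 | methyl (1S,4aS,8aS)-1-(hydroxymethyl)-8a-methyl-2,5-dimethylidenedecahydronaphthalene-1-carboxylate | C=C1CCC[C@@]2(C)[C@H]1CCC(=C)[C@@]2(C(=O)OC)CO | intermediate
18 | methyl (1S,2S,4aS,8aS)-1-(hydroxymethyl)-2,8a-dimethyl-5-methylidenedecahydronaphthalene-1-carboxylate | C=C1CCC[C@@]2(C)[C@H]1CC[C@H](C)[C@@]2(C(=O)OC)CO | intermediate
19 | (1S,2S,4aS,8aS)-1-(hydroxymethyl)-2,8a-dimethyl-5-methylidenedecahydronaphthalene-1-carbaldehyde | C=C1CCC[C@@]2(C)[C@H]1CC[C@H](C)[C@@]2(C=O)CO | intermediate
20 | hydrazone of 19 | C=C1CCC[C@@]2(C)[C@H]1CC[C@H](C)[C@@]2(C=NN)CO | intermediate (not isolated)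
21 | [(1R,2S,4aS,8aS)-1,2,8a-trimethyl-5-methylidenedecahydronaphthalen-1-yl]methanol | C=C1CCC[C@@]2(C)[C@H]1CC[C@H](C)[C@@]2(C)CO | intermediate
22 | (1R,2S,4aS,8aS)-1,2,8a-trimethyl-5-methylidenedecahydronaphthalene-1-carbaldehyde | C=C1CCC[C@@]2(C)[C@H]1CC[C@H](C)[C@@]2(C)C=O | intermediate
23 | 1,2,4,5-tetramethoxybenzene | COc1cc(OC)c(OC)cc1OC | starting material
24 | (2,3,5,6-tetramethoxyphenyl)lithium | [Li]c1c(OC)c(OC)cc(OC)c1OC | intermediate (not isolated)
25 | lithium alkoxide of the C11 benzylic alcohol (C11 epimers) | C=C1CCC[C@@]2(C)[C@H]1CC[C@H](C)[C@@]2(C)C(O[Li])c1c(OC)c(OC)cc(OC)c1OC | intermediate (not isolated)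
26 | O-{(2,3,5,6-tetramethoxyphenyl)[(1R,2S,4aS,8aS)-1,2,8a-trimethyl-5-methylidenedecahydronaphthalen-1-yl]methyl} S-methyl carbonodithioate (C11 epimers) | C=C1CCC[C@@]2(C)[C@H]1CC[C@H](C)[C@@]2(C)C(OC(=S)SC)c1c(OC)c(OC)cc(OC)c1OC | intermediate
27 | 1,2,4,5-tetramethoxy-3-{[(1R,2S,4aS,8aS)-1,2,8a-trimethyl-5-methylidenedecahydronaphthalen-1-yl]methyl}benzene | C=C1CCC[C@@]2(C)[C@H]1CC[C@H](C)[C@@]2(C)Cc1c(OC)c(OC)cc(OC)c1OC | intermediate
28 | 2,5-dimethoxy-3-{[(1R,2S,4aS,8aS)-1,2,8a-trimethyl-5-methylidenedecahydronaphthalen-1-yl]methyl}cyclohexa-2,5-diene-1,4-dione | C=C1CCC[C@@]2(C)[C@H]1CC[C@H](C)[C@@]2(C)CC1=C(OC)C(=O)C=C(OC)C1=O | intermediate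
29 | 2-hydroxy-5-methoxy-3-{[(1R,2S,4aS,8aS)-1,2,8a-trimethyl-5-methylidenedecahydronaphthalen-1-yl]methyl}cyclohexa-2,5-diene-1,4-dione | C=C1CCC[C@@]2(C)[C@H]1CC[C@H](C)[C@@]2(C)CC1=C(O)C(=O)C=C(OC)C1=O | target

**Step count**

Total: 18 steps. Longest linear sequence: 18 steps (1 → 29); compounds 7, 11 and 23 enter at steps 4, 6 and 15.

**The three steps most likely to fail**

First, step 7, the step that rests on a proposed new method. What may go wrong: catalyst turnover may stall at the fully substituted acceptor, protodesilylation may outrun carbon–carbon bond formation, or the ligand may discriminate the two faces of C10 poorly. The fallback uses known chemistry, sets out from 12 and comes back to the route at 13. Stoichiometric TiCl4 in CH2Cl2 at −78 °C, the classical achiral Lewis-acid-promoted intramolecular Hosomi–Sakurai conjugate addition, should give under the same chair control the racemic trans-cyclohexylmalonate F1, which is the racemate of 13. The enantiomers of F1 are then separated by preparative chromatography on a chiral stationary phase, and the enantiomer that has the configuration drawn for 13 continues as 13.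

Second, step 11. What may go wrong: once the directed reduction slows, the cationic iridium hydride may also saturate or isomerise the methylidene group of ring A. The fallback sets out from 17, comes back to the route at 18 and masks the ring A alkene first. mCPBA with NaHCO3 in CH2Cl2 at 0 °C should epoxidise this more exposed alkene in preference to the methylidene group of ring B, which is screened on both faces and deactivated by the allylic ester, giving the spiro-epoxide F2, which is 17 with an oxirane in place of its C4=C15 bond. Hydroxyl-directed hydrogenation with the same iridium catalyst then has a single alkene to reduce and should give the saturated spiro-epoxide F3, the corresponding oxirane of 18. Deoxygenation with triphenylphosphine and catalytic methyltrioxorhenium restores the methylidene group and delivers 18.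

Third, step 8. What may go wrong: enolisation and carbometalation at the neopentyl malonate carbon next to quaternary C10 may be slow, so that acid-induced migration of the ring A methylidene double bond into the ring competes at 110 °C. The fallback sets out from 13 and comes back to the route at 14. Manganese triacetate in ethanol should generate the malonyl radical by oxidation; 6-exo-dig addition of this radical to the alkyne and hydrogen abstraction from the solvent by the vinyl radical form the same C8–C9 bond by a radical pathway and give 14 directly, so this fallback makes no compound outside the compound list and its line is F0.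

**Further compounds**

F1 | step 7 | racemic dimethyl 2-[trans-2-(but-3-yn-1-yl)-1-methyl-3-methylidenecyclohexyl]propanedioate (racemic trans-cyclohexylmalonate, racemate of 13) | C=C1CCC[C@@](C(C(=O)OC)C(=O)OC)(C)[C@H]1CCC#C.C=C1CCC[C@](C(C(=O)OC)C(=O)OC)(C)[C@@H]1CCC#C
F2 | step 11 | 4,15-epoxide of 17 (spiro-epoxide, oxirane at C4, either configuration) | C1OC12CCC[C@@]3(C)[C@H]2CCC(=C)[C@@]3(C(=O)OC)CO
F3 | step 11 | 4,15-epoxide of 18 (saturated spiro-epoxide, oxirane at C4, either configuration) | C1OC12CCC[C@@]3(C)[C@H]2CC[C@H](C)[C@@]3(C(=O)OC)CO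
F0 | step 8 | none | none
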